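The readings are simulated on assumed constants; noise was put on by code.

**Hot minutes.** Count each flask's time at 60 °C in lifetimes of Tgt before you choose a recipe.

| flask | Oth | Oth2 | temperature | remark | time |
|---|---|---|---|---|---|
| Monday's | 1 mM | 1 equiv | 55 °C | run made earlier |  |
| Tuesday's | 0.50 mM | 1 equiv | 66 °C | run made earlier |  |
| Sunday's | 2 mM | 1 equiv | 55 °C | run made earlier |  |
| Thursday's | 1 mM | 0.50 equiv | 66 °C | run made earlier |  |
| north | 1.0 mM | 1.00 equiv (fed, over 1.0 min) | 60 °C | all else is in the flask from the start; the feed brings no volume worth counting | 5.0 min |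
| north-west | 1.0 mM | 1.00 equiv | 60 °C | everything together at the start | 5.0 min |
| south-east | 1.0 mM | 1.00 equiv |  | everything together at the start at 30 °C, warmed to 60 °C at 1.0 min | 5.0 min |
| south | 1.0 mM | 1.00 equiv (fed, over 1.0 min) |  | the addition at 30 °C, then warmed to 60 °C; the feed brings no volume worth counting | 5.0 min |

| run | time / min | Tgt / % | Oth3 / % |
|---|---|---|---|
| Monday's | 0.417 | 33.3 | 56.5 |
| Monday's | 0.833 | 28.5 | 62.0 |
| Monday's | 1.33 | 23.7 | 66.3 |
| Monday's | 1.50 | 22.5 | 68.6 |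
| Monday's | 2.00 | 18.8 | 71.3 |
| Monday's | 2.50 | 15.2 | 73.5 |
| Monday's | 3.00 | 13.6 | 76.4 |
| Tuesday's | 0.500 | 12.5 | 85.5 |
| Tuesday's | 1.00 | 8.6 | 87.8 |
| Tuesday's | 1.50 | 6.7 | 90.4 |
| Tuesday's | 2.50 | 3.3 | 95.2 |
| Tuesday's | 3.00 | 1.5 | 95.2 |
| Tuesday's | 4.00 | 0.4 | 96.2 |
| Sunday's | 0.333 | 42.6 | 42.7 |
| Sunday's | 0.500 | 38.8 | 43.5 |
| Sunday's | 0.667 | 37.0 | 46.1 |
| Sunday's | 1.00 | 33.2 | 50.9 |
| Sunday's | 1.50 | 28.7 | 56.3 |
| Sunday's | 2.50 | 20.9 | 63.4 |
| Sunday's | 4.00 | 12.4 | 72.3 |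
| Thursday's | 0.333 | 6.9 | 42.3 |
| Thursday's | 1.00 | 3.9 | 45.1 |
| Thursday's | 2.00 | 2.8 | 47.7 |
| Thursday's | 3.00 | 1.7 | 47.8 |
| Thursday's | 4.00 | 0.2 | 49.6 |

(standard deviation of a reading: 0.5 percentage points)



- which flask leads in share of Tgt in Tgt plus Oth3 ("all alike" within 1.5 percentage points) (north / north-west / south-east / south / all alike)
- share of Tgt in Tgt plus Oth3 at the end, north
- share of Tgt in Tgt plus Oth3 at the end, north-west
- share of Tgt in Tgt plus Oth3 at the end, south-east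
- share of Tgt in Tgt plus Oth3 at the end, south

**Drain constant.** Monday's Tgt falls from 33.3% to 13.6% between 0.417 min and 3.00 min, so I read a loss of 0.347 min⁻¹. Sunday's run, with twice the Oth, reads 0.337 min⁻¹, so I treat the loss as pseudo-first-order. Tuesday's run reads 0.666 min⁻¹ at 66 °C. Interpolating the logarithm gives 0.466 min⁻¹ for kd, the drain constant, the first-order rate constant of Tgt's loss at 60 °C.

**The puzzle.** North-west gets 2.33 lifetimes and south-east 1.87, so south-east's cold start saves Tgt by a factor of 1.59. Yet I expect a wider gap. Monday's first share of Tgt in Tgt plus Oth3 is 37.1%. Sunday's first ratio of Tgt to Oth3 is 1.69 times Monday's, for twice the charge at the same temperature, so one such step down from Monday's reckons 0.348 for half the charge at 55 °C. Tuesday's run, with that charge at 66 °C, reads 0.146, less than that reckoning. I therefore read heat as lowering the first ratio, and, extrapolating to 30 °C, cold mixing as starting richer in Tgt. Running Monday's share back to zero time gives 42.9%. I commit to north-west below 4.16% and south-east above 6.63%.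

**The forecast.** It gives north 1.1%, north-west 3.2%, south-east 10.3% (7.5% to 13.5%) and south 8%: “South-east leads, though the feed estimates are uncertain.”

**The result.** south-east leads, with 9.44%, against north 0.0419%, north-west 3.33% and south 5.85%.

    Oth + Oth2 ⇌ Tgt (K = 24000 M⁻¹, k = 190 M⁻¹ s⁻¹, Ea = 39.0 kJ mol⁻¹, ΔH = −22.0 kJ mol⁻¹)
    Oth + Oth2 → Oth3, rate k2*[Oth] as long as [Oth2] is above zero (k = 0.140 s⁻¹, Ea = 85.0 kJ mol⁻¹)
    Oth2 + Tgt → Sdp2 (k = 44.0 M⁻¹ s⁻¹, Ea = 45.0 kJ mol⁻¹)
    Oth2 → Sdp (k = 3.80 × 10⁻⁵ s⁻¹, Ea = 117 kJ mol⁻¹)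
    (constants at 60 °C)

**One neighbour.** South-east holds 52.0% Tgt at 1.00 min, when it is warmed, and 1.87 lifetimes from there reckon 8.05% at 5.0 min; at that end south-east holds 7.85%. The same flask stopped at 2.0 min has had 0.466 lifetimes, which reckons 32.6%. That stopped flask holds 32.6% Tgt.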